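**Retrosynthetic overview**
1. The pyran ring is formed last. O1–C8a comes from intramolecular addition–elimination of a tertiary alcohol on a 2-methoxyquinone. C4–C4a comes from Suzuki coupling of a Z-alkenylboronate with 3-bromo-2,5-dimethoxybenzoquinone, whose ring is taken from p-benzoquinone.
2. The C2 carbinol traces back from the Z-boronate to a tertiary propargylic alcohol, then to the Sharpless epoxide of an E-trisubstituted allylic alcohol, then to a terminal alkyne (carboalumination).
3. The exocyclic methylene comes from a 2,2,6-trisubstituted cyclohexanone. The ring CH(CH3) centre is set by reagent-controlled enolate protonation.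
4. Key step: the cyclohexanone ring is formed first, by one-carbon ring expansion of 2-methylcyclopentanone with 5-diazohex-1-yne (1,2-alkyl shift with loss of N2). This step sets the quaternary centre.
5. Building blocks: hex-5-yn-2-one, 2-methylcyclopentanone, p-benzoquinone.

Assumption: the sense of induction of the new catalyst (step 2) and of the chiral proton source (step 3) is fixed in a pilot run. Both antipodes of each are accessible, and the one giving the drawn configuration is used.

**Step 1**
Reactants: 1 hex-5-yn-2-one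
Product: 2 hex-5-yn-2-one hydrazone
Conditions: N2H4·H2O (8 equiv), EtOH, 0 °C to rt
Reagents that add atoms: hydrazine NN
Why: Simple carbonyl condensation (hydrazone formation), in which the large excess of hydrazine suppresses azine formation and no stereocentre is involved.

**Step 2**
Reactants: 2 hex-5-yn-2-one hydrazone; 3 2-methylcyclopentan-1-one (racemic, 3 equiv)
Product: 5 (2R)-2-(but-3-yn-1-yl)-2,6-dimethylcyclohexan-1-one (C6 epimer mixture), via 5-diazohex-1-yne 4 (not isolated)
Conditions: Ag2O, MgSO4, Et2O, −20 °C, cold filtration; slow addition to 3, Sc(OTf)3 (10 mol %), chiral N,N′-dioxide ligand L3-PiPr2 (pipecolic acid/2,6-diisopropylaniline type, 11 mol %), 4 Å MS, CH2Cl2, −78 to −40 °C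
Reagents that add atoms: none
Why: Proposed new method: the trivalent-scandium/N,N′-dioxide Lewis acid binds the ketone oxygen, the nucleophilic diazo carbon of 4 adds to C=O, and in the β-oxido diazonium the unsubstituted ring CH2 antiperiplanar to N2 migrates (1,2-alkyl shift, the less substituted carbon moving as is usual in diazoalkane homologations) with inversion at the diazo carbon as N2 leaves, so the six-membered ring forms and the quaternary configuration depends only on which prochiral face of 4 (CH3 versus CH2CH2C≡CH) the chiral pocket admits; the closest known reaction types are the Sc(OTf)3-catalysed Büchner–Curtius–Schlotterbeck/Tiffeneau–Demjanov-type homologation of cycloalkanones with aryl diazoalkanes and the Sc(OTf)3/N,N′-dioxide asymmetric homologation with α-alkyl-α-diazo esters, neither shown for a non-stabilised dialkyl diazoalkane.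

**Step 3**
Reactants: 5 (2R)-2-(but-3-yn-1-yl)-2,6-dimethylcyclohexan-1-one (C6 epimer mixture)
Product: 7 (2R,6R)-2-(but-3-yn-1-yl)-2,6-dimethylcyclohexan-1-one, via dilithio enolate-acetylide 6 (not isolated)
Conditions: LDA (2.2 equiv), THF, 0 °C; chiral Kemp's-triacid imide–oxazoline proton source (0.2 equiv), slow addition of BHT (2.3 equiv), −78 °C
Reagents that add atoms: none
Why: Asymmetric enolate protonation, in which only C6–H can enolise, the planar enolate erases the C6 mixture, and the chiral imide (regenerated by BHT) delivers the proton to one face under reagent control as known for the lithium enolate of 2,2,6-trimethylcyclohexanone, giving 6R (6-CH3 cis to the chain) with the minor epimer removable as a diastereomer.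

**Step 4**
Reactants: 7 (2R,6R)-2-(but-3-yn-1-yl)-2,6-dimethylcyclohexan-1-one
Product: 8 (1R,3R)-1-(but-3-yn-1-yl)-1,3-dimethyl-2-methylidenecyclohexane
Conditions: Zn, CH2Br2, TiCl4 (pre-aged reagent), THF/CH2Cl2, 0 °C to rt
Reagents that add atoms: dibromomethane BrCBr
Why: Takai–Lombardo methylenation uses a non-basic gem-dimetallic reagent that converts hindered enolisable ketones into methylene compounds without α-epimerisation and leaves the alkyne alone.

**Step 5**
Reactants: 8 (1R,3R)-1-(but-3-yn-1-yl)-1,3-dimethyl-2-methylidenecyclohexane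
Product: 10 (2E)-5-[(1R,3R)-1,3-dimethyl-2-methylidenecyclohexyl]-3-methylpent-2-en-1-ol, via (E)-alkenyldimethylalane 9 (not isolated)
Conditions: Me3Al (2.5 equiv), Cp2ZrCl2 (0.25 equiv), CH2Cl2, 0 °C to rt; n-BuLi, THF/hexane, −78 °C; (CH2O)n, rt
Reagents that add atoms: trimethylaluminium C[Al](C)C; formaldehyde (as paraformaldehyde) C=O
Why: Negishi zirconium-catalysed carboalumination adds CH3 and Al syn with CH3 on the internal carbon, and the derived alanate attacks formaldehyde with retention, so only the E-trisubstituted allylic alcohol forms while the hindered 1,1-disubstituted alkene is inert.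

**Step 6**
Reactants: 10 (2E)-5-[(1R,3R)-1,3-dimethyl-2-methylidenecyclohexyl]-3-methylpent-2-en-1-ol
Product: 11 [(2S,3S)-3-{2-[(1R,3R)-1,3-dimethyl-2-methylidenecyclohexyl]ethyl}-3-methyloxiran-2-yl]methanol
Conditions: Ti(OiPr)4 (10 mol %), L-(+)-DET (12 mol %), t-BuOOH, 4 Å MS, CH2Cl2, −20 °C
Reagents that add atoms: tert-butyl hydroperoxide CC(C)(C)OO
Why: Sharpless asymmetric epoxidation with L-(+)-tartrate gives the (2S,3S)-epoxide of an E-allylic alcohol under pure reagent control (as for geraniol), fixing the tertiary C–O centre that becomes C2 of the chromene and ignoring the non-allylic methylene group.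

**Step 7**
Reactants: 11 [(2S,3S)-3-{2-[(1R,3R)-1,3-dimethyl-2-methylidenecyclohexyl]ethyl}-3-methyloxiran-2-yl]methanol
Product: 12 (2S,3R)-3-(chloromethyl)-2-{2-[(1R,3R)-1,3-dimethyl-2-methylidenecyclohexyl]ethyl}-2-methyloxirane
Conditions: PPh3, CCl4, NaHCO3, reflux
Reagents that add atoms: tetrachloromethane ClC(Cl)(Cl)Cl
Why: The Appel reaction replaces the primary OH under neutral buffered conditions without opening the epoxide (the descriptor change at the CH carbon is only a priority change).

**Step 8**
Reactants: 12 (2S,3R)-3-(chloromethyl)-2-{2-[(1R,3R)-1,3-dimethyl-2-methylidenecyclohexyl]ethyl}-2-methyloxirane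
Product: 13 (3S)-5-[(1R,3R)-1,3-dimethyl-2-methylidenecyclohexyl]-3-methylpent-1-yn-3-ol
Conditions: n-BuLi (3.5 equiv), THF, −78 to −30 °C; H2O
Reagents that add atoms: none
Why: Base-induced double elimination of a 2,3-epoxy chloride (Takano–Yadav propargylic alcohol synthesis) opens the epoxide at the CH carbon and then expels chloride, so the tertiary C–O bond is never broken and the centre is retained as 3S.

**Step 9**
Reactants: 13 (3S)-5-[(1R,3R)-1,3-dimethyl-2-methylidenecyclohexyl]-3-methylpent-1-yn-3-ol
Product: 15 (1Z,3S)-5-[(1R,3R)-1,3-dimethyl-2-methylidenecyclohexyl]-3-methyl-1-(4,4,5,5-tetramethyl-1,3,2-dioxaborolan-2-yl)pent-1-en-3-ol, via O-boryl Z-alkenylboronate 14 (not isolated)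
Conditions: HBpin (2.1 equiv), [Rh(cod)Cl]2 (1.5 mol %), P(iPr)3 (6 mol %), Et3N, cyclohexane, rt; aqueous work-up
Reagents that add atoms: pinacolborane B1OC(C)(C)C(C)(C)O1
Why: Rhodium-catalysed formal trans-hydroboration of a terminal alkyne proceeds through a monovalent-rhodium vinylidene and gives the Z-alkenylboronate, the first equivalent of HBpin masking the OH as a borate that falls off on work-up and the hindered methylene group reacting far more slowly than the alkyne.

**Step 10**
Reactants: 16 1,4-benzoquinone (3 equiv)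
Product: 17 2,5-dimethoxy-1,4-benzoquinone
Conditions: MeOH, ZnCl2, reflux
Reagents that add atoms: methanol CO
Why: Two rounds of Lewis-acid-promoted conjugate addition of methanol and re-oxidation by excess quinone give the sparingly soluble 2,5-isomer, the first methoxy group directing the second addition to C5.

**Step 11**
Reactants: 17 2,5-dimethoxy-1,4-benzoquinone
Product: 18 3-bromo-2,5-dimethoxy-1,4-benzoquinone
Conditions: Br2 (1.0 equiv), NaOAc, AcOH, rt
Reagents that add atoms: bromine BrBr
Why: Electrophilic bromination at the nucleophilic β-carbon of the vinylogous ester followed by loss of HBr (addition–elimination) gives the monobromide, the two free ring positions being equivalent.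

**Step 12**
Reactants: 15 (1Z,3S)-5-[(1R,3R)-1,3-dimethyl-2-methylidenecyclohexyl]-3-methyl-1-(4,4,5,5-tetramethyl-1,3,2-dioxaborolan-2-yl)pent-1-en-3-ol; 18 3-bromo-2,5-dimethoxy-1,4-benzoquinone
Product: 20 metachromin E, (2S)-2-{2-[(1R,3R)-1,3-dimethyl-2-methylidenecyclohexyl]ethyl}-6-methoxy-2-methyl-2H-chromene-5,8-dione, via Z-hydroxyalkenyl dimethoxyquinone 19 (not isolated)
Conditions: Pd(dppf)Cl2 (5 mol %), K3PO4·H2O (3 equiv), THF, 40 °C, dark
Reagents that add atoms: none
Why: Suzuki–Miyaura coupling keeps the Z geometry, which places the tertiary alkoxide next to C2–OMe of the vinylogous ester, so oxa-Michael addition/β-elimination of methoxide closes the 2H-pyran without touching the C–O bond of the stereocentre (retention, 2S).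

**Compound list**
1 | hex-5-yn-2-one | CC(=O)CCC#C | starting material
2 | hex-5-yn-2-one hydrazone | CC(CCC#C)=NN | intermediate
3 | 2-methylcyclopentan-1-one (racemic) | CC1CCCC1=O | starting material
4 | 5-diazohex-1-yne | CC(CCC#C)=[N+]=[N-] | intermediate
5 | (2R)-2-(but-3-yn-1-yl)-2,6-dimethylcyclohexan-1-one, C6 epimer mixture | O=C1C(C)CCC[C@]1(C)CCC#C | intermediate
6 | dilithium salt: (6R)-6-(4-lithiobut-3-yn-1-yl)-2,6-dimethylcyclohex-1-en-1-olate | [Li+].[Li+].[O-]C1=C(C)CCC[C@]1(C)CCC#[C-] | intermediate
7 | (2R,6R)-2-(but-3-yn-1-yl)-2,6-dimethylcyclohexan-1-one | O=C1[C@H](C)CCC[C@]1(C)CCC#C | intermediate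
8 | (1R,3R)-1-(but-3-yn-1-yl)-1,3-dimethyl-2-methylidenecyclohexane | C=C1[C@H](C)CCC[C@]1(C)CCC#C | intermediate
9 | {(1E)-4-[(1R,3R)-1,3-dimethyl-2-methylidenecyclohexyl]-2-methylbut-1-en-1-yl}dimethylalane | C=C1[C@H](C)CCC[C@]1(C)CC/C(C)=C/[Al](C)C | intermediate
10 | (2E)-5-[(1R,3R)-1,3-dimethyl-2-methylidenecyclohexyl]-3-methylpent-2-en-1-ol | C=C1[C@H](C)CCC[C@]1(C)CC/C(C)=C/CO | intermediate
11 | [(2S,3S)-3-{2-[(1R,3R)-1,3-dimethyl-2-methylidenecyclohexyl]ethyl}-3-methyloxiran-2-yl]methanol | C=C1[C@H](C)CCC[C@]1(C)CC[C@]2(C)O[C@H]2CO | intermediate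
12 | (2S,3R)-3-(chloromethyl)-2-{2-[(1R,3R)-1,3-dimethyl-2-methylidenecyclohexyl]ethyl}-2-methyloxirane | C=C1[C@H](C)CCC[C@]1(C)CC[C@]2(C)O[C@H]2CCl | intermediate
13 | (3S)-5-[(1R,3R)-1,3-dimethyl-2-methylidenecyclohexyl]-3-methylpent-1-yn-3-ol | C=C1[C@H](C)CCC[C@]1(C)CC[C@@](O)(C)C#C | intermediate
14 | O-(pinacolatoboryl) ether of 15 | C=C1[C@H](C)CCC[C@]1(C)CC[C@@](OB2OC(C)(C)C(C)(C)O2)(C)/C=C\B3OC(C)(C)C(C)(C)O3 | intermediate
15 | (1Z,3S)-5-[(1R,3R)-1,3-dimethyl-2-methylidenecyclohexyl]-3-methyl-1-(4,4,5,5-tetramethyl-1,3,2-dioxaborolan-2-yl)pent-1-en-3-ol | C=C1[C@H](C)CCC[C@]1(C)CC[C@@](O)(C)/C=C\B2OC(C)(C)C(C)(C)O2 | intermediate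
16 | 1,4-benzoquinone | O=C1C=CC(=O)C=C1 | starting material
17 | 2,5-dimethoxy-1,4-benzoquinone | COC1=CC(=O)C(OC)=CC1=O | intermediate
18 | 3-bromo-2,5-dimethoxy-1,4-benzoquinone | COC1=CC(=O)C(OC)=C(Br)C1=O | intermediate
19 | 3-{(1Z,3S)-5-[(1R,3R)-1,3-dimethyl-2-methylidenecyclohexyl]-3-hydroxy-3-methylpent-1-en-1-yl}-2,5-dimethoxy-1,4-benzoquinone | C=C1[C@H](C)CCC[C@]1(C)CC[C@@](O)(C)/C=C\C2=C(OC)C(=O)C=C(OC)C2=O | intermediate
20 | metachromin E, (2S)-2-{2-[(1R,3R)-1,3-dimethyl-2-methylidenecyclohexyl]ethyl}-6-methoxy-2-methyl-2H-chromene-5,8-dione | C=C1[C@H](C)CCC[C@]1(C)CC[C@@]1(C)C=CC2=C(O1)C(=O)C=C(OC)C2=O | target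

**Total step count:** 12. **Longest linear sequence:** 10 (steps 1–9 and 12).

**Steps most likely to fail**

*Step 2 (new ring expansion).*
- Risks: acid-induced decay of 4, epoxide formation instead of migration, and weak discrimination of CH3 against the butynyl arm.
- The fallback uses known chemistry only. It sets out from 3 and comes back at 5.
- Ketone 3 is ring-expanded with diazoethane under BF3·OEt2 (CH2 migration) to 2,6-dimethylcyclohexan-1-one F1.
- Condensation with (S)-1-phenylethanamine gives (S)-N-(2,6-dimethylcyclohexylidene)-1-phenylethanamine F2.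
- The secondary enamine tautomer of F2 adds to methyl acrylate (d'Angelo deracemising Michael addition). Aqueous AcOH then gives methyl 3-[(1R)-1,3-dimethyl-2-oxocyclohexyl]propanoate F3.
- LiAlH4 gives (2R)-2-(3-hydroxypropyl)-2,6-dimethylcyclohexan-1-ol F4.
- Swern oxidation gives 3-[(1R)-1,3-dimethyl-2-oxocyclohexyl]propanal F5.
- The Ohira–Bestmann reagent with K2CO3/MeOH turns CHO into C≡CH, which is 5.

*Step 3 (protonation).*
- Risks: slow deprotonation of the hindered ketone, and proton return from diisopropylamine that lowers the diastereomer ratio.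
- The fallback sets out from 5 and comes back at 7. It replaces kinetic reagent control by equilibration and separation.
- Ketone 5 is equilibrated with DBU in toluene, and 7 is isolated by chromatography.
- The unwanted C6 epimer, which is a component of 5, is returned to the equilibration. No new compound is made.

*Step 12 (coupling on a base-sensitive bromoquinone, then ring closure).*
- Risks: hydrolysis or substitution of 18 by the base, and quinone-induced loss of zerovalent palladium.
- The fallback sets out from 18 (together with 15) and comes back at 19.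
- Na2S2O4 reduces 18 to 3-bromo-2,5-dimethoxybenzene-1,4-diol F6.
- Me2SO4/K2CO3 gives 3-bromo-1,2,4,5-tetramethoxybenzene F7, a base-stable arene.
- F7 is coupled with 15 under Pd(dppf)Cl2/K3PO4 to give (1Z,3S)-5-[(1R,3R)-1,3-dimethyl-2-methylidenecyclohexyl]-3-methyl-1-(2,3,5,6-tetramethoxyphenyl)pent-1-en-3-ol F8.
- (NH4)2Ce(NO3)6 in MeCN/H2O oxidises F8 to 19. Both possible para-quinones are the same compound.
- Quinone 19 is closed to 20 with K3PO4 as in step 12.

**Further compounds**
F1 | step 2 | 2,6-dimethylcyclohexan-1-one (cis/trans) | CC1CCCC(C)C1=O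
F2 | step 2 | (S)-N-(2,6-dimethylcyclohexylidene)-1-phenylethanamine | C[C@H](N=C1C(C)CCCC1C)c1ccccc1
F3 | step 2 | methyl 3-[(1R)-1,3-dimethyl-2-oxocyclohexyl]propanoate (C3 epimers) | O=C1C(C)CCC[C@]1(C)CCC(=O)OC
F4 | step 2 | (2R)-2-(3-hydroxypropyl)-2,6-dimethylcyclohexan-1-ol (mixture at C1 and C6) | OC1C(C)CCC[C@]1(C)CCCO
F5 | step 2 | 3-[(1R)-1,3-dimethyl-2-oxocyclohexyl]propanal (C3 epimers) | O=C1C(C)CCC[C@]1(C)CCC=O
F0 | step 3 | none | none
F6 | step 12 | 3-bromo-2,5-dimethoxybenzene-1,4-diol | COc1cc(O)c(OC)c(Br)c1O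
F7 | step 12 | 3-bromo-1,2,4,5-tetramethoxybenzene | COc1cc(OC)c(OC)c(Br)c1OC
F8 | step 12 | (1Z,3S)-5-[(1R,3R)-1,3-dimethyl-2-methylidenecyclohexyl]-3-methyl-1-(2,3,5,6-tetramethoxyphenyl)pent-1-en-3-ol | C=C1[C@H](C)CCC[C@]1(C)CC[C@@](O)(C)/C=C\c2c(OC)c(OC)cc(OC)c2OC
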